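The route opens the nine-membered oxacycle (O–C3–C4=C5–C6–C7–C8–C9–C10) at C4=C5, the one olefinic ring bond that belongs to neither the furanone nor the lactone: a cis trisubstituted olefin linking furanone C3 to lactone C6. Ring-closing metathesis of a diene that already carries the furanone, the trans α-methylene lactone and the C8 tiglate forges this olefin, and with it the oxonine and the ten-membered carbocycle, in one operation; ring size enforces the Z geometry. The diene arises from a Barbier union (C7–C8, setting C7 and C8) of a citramalate-derived furanone aldehyde with an enantioenriched α-(bromomethyl)-γ-vinylbutenolide.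

Key step: step 14

Remark: the C8 ester is read as tiglate ((E)-2-methylbut-2-enoate); germacrane numbering is used (C1 ketone, C2=C3 furanone enol ether, C4=C5 with C15H2OH on C4, C6 lactone carbinol, C7, C8 ester carbinol, C9, C10 quaternary with C14H3, C11=C13 methylene, C12 lactone carbonyl); in step 8 the ProPhenol antipode is the one that gives the 3R carbinol (taken as S,S).

Step 1
Reactants: 1 2-bromoprop-2-en-1-ol
Product: 2 [(2-bromoprop-2-en-1-yl)oxy](tert-butyl)dimethylsilane
Conditions: TBSCl, imidazole, CH2Cl2, 0 °C → rt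
Reagents that add atoms: tert-butyldimethylsilyl chloride, CC(C)(C)[Si](C)(C)Cl
Why: Imidazole-promoted silylation of the primary allylic alcohol (standard silyl ether protection) masks the future C15 hydroxyl while the vinyl bromide is untouched.

Step 2
Reactants: 2 [(2-bromoprop-2-en-1-yl)oxy](tert-butyl)dimethylsilane; 3 ethynyltrimethylsilane
Product: 4 tert-butyldimethyl{[2-methylidene-4-(trimethylsilyl)but-3-yn-1-yl]oxy}silane
Conditions: PdCl2(PPh3)2 (3 mol%), CuI (6 mol%), Et3N, THF, 50 °C
Reagents that add atoms: none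
Why: Sonogashira coupling of the vinyl bromide with the terminal alkyne builds the C2–C3–C4(C15) enyne, the TMS group blocking the second alkyne terminus and the allylic silyl ether being too poor a leaving group for Pd(0) ionisation.

Step 3
Reactants: 5 (R)-citramalic acid
Product: 6 2-[(4R)-2,2,4-trimethyl-5-oxo-1,3-dioxolan-4-yl]acetic acid
Conditions: 2,2-dimethoxypropane, TsOH·H2O (cat.), rt
Reagents that add atoms: 2,2-dimethoxypropane, COC(C)(C)OC
Why: Acid-catalysed transacetalisation ties the tertiary hydroxyl and the adjacent carboxyl into a five-membered dioxolanone (preferred over the six-membered alternative with the distal carboxyl), which differentiates the two acids without touching the chiral-pool stereocentre that becomes C10.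

Step 4
Reactants: 6 2-[(4R)-2,2,4-trimethyl-5-oxo-1,3-dioxolan-4-yl]acetic acid
Product: 8 (3R)-3-hydroxy-3-methyloxolan-2-one, via hydroxyethyl dioxolanone 7 (not isolated)
Conditions: BH3·SMe2, THF, 0 °C → rt; MeOH; then TsOH·H2O (cat.), CH2Cl2, rt
Reagents that add atoms: none
Why: Borane reduces the free carboxylic acid chemoselectively through an acyloxyborane while the dioxolanone ester is spared, and acid then drives translactonisation of the γ-hydroxy dioxolanone to the five-membered lactone with loss of acetone, the quaternary centre being untouched.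

Step 5
Reactants: 4 tert-butyldimethyl{[2-methylidene-4-(trimethylsilyl)but-3-yn-1-yl]oxy}silane; 8 (3R)-3-hydroxy-3-methyloxolan-2-one
Product: 10 (3R)-7-{[tert-butyl(dimethyl)silyl]oxy}methyl-1,3-dihydroxy-3-methyloct-7-en-5-yn-4-one, via lithium acetylide 9 (not isolated)
Conditions: 4, MeLi·LiBr, THF, 0 °C → rt; then 8 (pre-treated with LiHMDS, THF, −78 °C), −78 → −30 °C; AcOH, −78 °C
Reagents that add atoms: none
Why: MeLi cleaves the alkynyl–silicon bond to the lithium acetylide, which acylates only once on the non-enolisable lactone (tertiary hydroxyl held as its lithium alkoxide) because the lithium lactolate persists until the acidic quench releases the ynone (acetylide addition to a lactone).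

Step 6
Reactants: 10 (3R)-7-{[tert-butyl(dimethyl)silyl]oxy}methyl-1,3-dihydroxy-3-methyloct-7-en-5-yn-4-one
Product: 12 (2R)-5-(3-{[tert-butyl(dimethyl)silyl]oxy}prop-1-en-2-yl)-2-(2-hydroxyethyl)-2-methylfuran-3(2H)-one, via enaminone 11 (not isolated)
Conditions: Et2NH, EtOH, rt; then AcOH/H2O, rt
Reagents that add atoms: none
Why: Conjugate addition of diethylamine to the ynone gives the β-enaminone, in which the tertiary C10 hydroxyl displaces the amine at C3 by addition–elimination to close the 3(2H)-furanone (classical amine-mediated cyclisation of α′-hydroxy ynones), the primary hydroxyl being unable to compete because it would have to form a seven-membered ring.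

Step 7
Reactants: 12 (2R)-5-(3-{[tert-butyl(dimethyl)silyl]oxy}prop-1-en-2-yl)-2-(2-hydroxyethyl)-2-methylfuran-3(2H)-one
Product: 13 2-[(2R)-5-(3-{[tert-butyl(dimethyl)silyl]oxy}prop-1-en-2-yl)-2-methyl-3-oxo-2,3-dihydrofuran-2-yl]acetaldehyde
Conditions: Dess–Martin periodinane, NaHCO3, CH2Cl2, 0 °C → rt
Reagents that add atoms: none
Why: Dess–Martin oxidation under buffered, non-basic conditions should give the aldehyde without E1cB loss of the β-positioned furanone oxygen, and the product is used without delay.

Step 8
Reactants: 14 acrolein; 15 tert-butyldimethyl(prop-2-yn-1-yloxy)silane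
Product: 17 (3R)-6-{[tert-butyl(dimethyl)silyl]oxy}hex-1-en-4-yn-3-ol, via methylzinc acetylide 16 (not isolated)
Conditions: 15, Me2Zn, (S,S)-ProPhenol (20 mol%), Ph3P=O (40 mol%), toluene, 0 °C; then 14, 4 °C
Reagents that add atoms: none
Why: Zinc–ProPhenol-catalysed enantioselective alkynylation, in which the alkynylzinc adds 1,2 to the enal inside the chiral dinuclear zinc pocket, sets the future C6 carbinol as R.

Step 9
Reactants: 17 (3R)-6-{[tert-butyl(dimethyl)silyl]oxy}hex-1-en-4-yn-3-ol
Product: 19 (3R,4Z)-6-{[tert-butyl(dimethyl)silyl]oxy}-5-iodohexa-1,4-dien-3-ol, via cyclic alkenylalanate 18 (not isolated)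
Conditions: Red-Al, THF, 0 °C → rt; EtOAc; then I2, THF, −78 → 0 °C
Reagents that add atoms: iodine, II
Why: Hydroxyl-directed trans-hydroalumination delivers hydride to the proximal alkyne carbon and aluminium to the distal one within a five-membered alkoxyalanate, and iodinolysis with retention gives the Z iodoalkene with iodine cis to the carbinol, the silyl ether being too poor a leaving group for allene formation at this temperature.

Step 10
Reactants: 19 (3R,4Z)-6-{[tert-butyl(dimethyl)silyl]oxy}-5-iodohexa-1,4-dien-3-ol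
Product: 20 (5R)-3-({[tert-butyl(dimethyl)silyl]oxy}methyl)-5-ethenylfuran-2(5H)-one
Conditions: PdCl2(PPh3)2 (5 mol%), CO (1 atm), K2CO3, THF, rt
Reagents that add atoms: carbon monoxide, [C-]#[O+]
Why: Palladium-catalysed carbonylative lactonisation (oxidative addition to the vinyl iodide, CO insertion, capture of the acylpalladium by the cis-disposed hydroxyl) closes the butenolide and installs C12 without touching the C6 stereocentre.

Step 11
Reactants: 20 (5R)-3-({[tert-butyl(dimethyl)silyl]oxy}methyl)-5-ethenylfuran-2(5H)-one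
Product: 21 (5R)-3-(bromomethyl)-5-ethenylfuran-2(5H)-one
Conditions: Ph3PBr2, CH2Cl2, 0 °C → rt
Reagents that add atoms: triphenylphosphine dibromide, BrP(Br)(c1ccccc1)(c1ccccc1)c1ccccc1
Why: Triphenylphosphine dibromide converts the primary allylic silyl ether directly into the bromide through an alkoxyphosphonium bromide (SN2), under non-basic conditions that spare the acidic γ-hydrogen at C6.

Step 12
Reactants: 13 2-[(2R)-5-(3-{[tert-butyl(dimethyl)silyl]oxy}prop-1-en-2-yl)-2-methyl-3-oxo-2,3-dihydrofuran-2-yl]acetaldehyde; 21 (5R)-3-(bromomethyl)-5-ethenylfuran-2(5H)-one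
Product: 23 (2R)-5-(3-{[tert-butyl(dimethyl)silyl]oxy}prop-1-en-2-yl)-2-{(2S)-2-[(2R,3R)-2-ethenyl-4-methylidene-5-oxooxolan-3-yl]-2-hydroxyethyl}-2-methylfuran-3(2H)-one, via allylzinc bromide 22 (not isolated)
Conditions: Zn dust, THF/sat. aq NH4Cl, 0 °C → rt
Reagents that add atoms: none
Why: Barbier-type allylation in which zinc inserts into the allylic bromide and the allylzinc attacks the aldehyde through its γ-carbon C7 in a chair Zimmerman–Traxler transition state, anti to the C6 vinyl group (C7 set R, trans to C6) and with the ring-locked E-type allyl geometry and equatorial aldehyde residue (C8 set S, anti), the allylic transposition unveiling the α-methylene lactone; minor diastereomers, including those from the minor enantiomer of 21, are separated here.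

Step 13
Reactants: 23 (2R)-5-(3-{[tert-butyl(dimethyl)silyl]oxy}prop-1-en-2-yl)-2-{(2S)-2-[(2R,3R)-2-ethenyl-4-methylidene-5-oxooxolan-3-yl]-2-hydroxyethyl}-2-methylfuran-3(2H)-one; 24 tigloyl chloride
Product: 25 (1S)-2-[(2R)-5-(3-{[tert-butyl(dimethyl)silyl]oxy}prop-1-en-2-yl)-2-methyl-3-oxo-2,3-dihydrofuran-2-yl]-1-[(2R,3R)-2-ethenyl-4-methylidene-5-oxooxolan-3-yl]ethyl (2E)-2-methylbut-2-enoate
Conditions: pyridine, DMAP (cat.), CH2Cl2, 0 °C → rt
Reagents that add atoms: none
Why: DMAP-catalysed acylation of the secondary C8 alcohol proceeds with retention, the tiglate being the thermodynamically favoured E enoate and pyridine too weak a base to scramble it through a vinylketene.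

Step 14
Reactants: 25 (1S)-2-[(2R)-5-(3-{[tert-butyl(dimethyl)silyl]oxy}prop-1-en-2-yl)-2-methyl-3-oxo-2,3-dihydrofuran-2-yl]-1-[(2R,3R)-2-ethenyl-4-methylidene-5-oxooxolan-3-yl]ethyl (2E)-2-methylbut-2-enoate
Product: 26 15-O-(tert-butyldimethylsilyl)lychnophorolide B (4Z,6R,7R,8S,10R)
Conditions: Hoveyda–Grubbs II (15 mol%, in portions), 1,4-benzoquinone (30 mol%), toluene (1 mM), 90 °C, Ar sparge
Reagents that add atoms: none
Why: Ring-closing metathesis: the ruthenium alkylidene exchanges onto the unhindered C5 vinyl group of the lactone, the resulting C5 alkylidene adds across the 1,1-disubstituted C4 olefin through a ruthenacyclobutane, and cycloreversion releases ethylene and the C4=C5 olefin. The closest known reaction type is RCM of a monosubstituted/1,1-disubstituted diene pair to a medium-ring trisubstituted cycloalkene, including closures of furanone-bridged nine-membered rings. The one ring closed is the nine-membered oxacycle O–C3–C4=C5–C6–C7–C8–C9–C10 (and with it the ten-membered carbocyclic envelope), by olefin metathesis at C4=C5 and not by a polar cyclisation. No stereocentre is created; the only stereochemical element, the C4=C5 geometry, is dictated by the ring, since a nine-membered ring fused to the planar furanone can hold the olefin only with C3 and C6 cis (Z). The step needs site selectivity for C5/C4 over the α-methylene lactone and the tiglate, and cyclisation over dimerisation: the methylene lactone could only close a cyclobutene with C5, the tiglate is an electron-poor trisubstituted olefin that is inert to the carbene, and high dilution together with the turn imposed by the quaternary C10, the furanone oxygen bridge and the trans-disposed C6/C7 substituents favours closure. Ethylene removal drives the equilibrium and benzoquinone suppresses Ru–H olefin migration.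

Step 15
Reactants: 26 15-O-(tert-butyldimethylsilyl)lychnophorolide B (4Z,6R,7R,8S,10R)
Product: 27 lychnophorolide B
Conditions: HF·pyridine, pyridine, THF, 0 °C → rt
Reagents that add atoms: none
Why: Fluoride cleaves the primary allylic silyl ether under buffered conditions that the α-methylene lactone, the tiglate, the furanone and the allylic lactone C–O bond should tolerate.

Compound list
1 | 2-bromoprop-2-en-1-ol | C=C(Br)CO | starting material
2 | [(2-bromoprop-2-en-1-yl)oxy](tert-butyl)dimethylsilane | C=C(Br)CO[Si](C)(C)C(C)(C)C | intermediate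
3 | ethynyltrimethylsilane | C#C[Si](C)(C)C | starting material
4 | tert-butyldimethyl{[2-methylidene-4-(trimethylsilyl)but-3-yn-1-yl]oxy}silane | C=C(CO[Si](C)(C)C(C)(C)C)C#C[Si](C)(C)C | intermediate
5 | (R)-citramalic acid, (2R)-2-hydroxy-2-methylbutanedioic acid | OC(=O)[C@@](C)(CC(=O)O)O | starting material
6 | 2-[(4R)-2,2,4-trimethyl-5-oxo-1,3-dioxolan-4-yl]acetic acid | CC1(C)O[C@](C)(CC(=O)O)C(=O)O1 | intermediate
7 | (5R)-5-(2-hydroxyethyl)-2,2,5-trimethyl-1,3-dioxolan-4-one (not isolated) | CC1(C)O[C@](C)(CCO)C(=O)O1 | intermediate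
8 | (3R)-3-hydroxy-3-methyloxolan-2-one | C[C@@]1(O)CCOC1=O | intermediate
9 | {3-({[tert-butyl(dimethyl)silyl]oxy}methyl)but-3-en-1-yn-1-yl}lithium (not isolated) | [Li]C#CC(=C)CO[Si](C)(C)C(C)(C)C | intermediate
10 | (3R)-7-{[tert-butyl(dimethyl)silyl]oxy}methyl-1,3-dihydroxy-3-methyloct-7-en-5-yn-4-one | C=C(CO[Si](C)(C)C(C)(C)C)C#CC(=O)[C@@](C)(CCO)O | intermediate
11 | (3R,5E)-7-{[tert-butyl(dimethyl)silyl]oxy}methyl-6-(diethylamino)-1,3-dihydroxy-3-methylocta-5,7-dien-4-one (not isolated) | CCN(CC)/C(=C/C(=O)[C@@](C)(CCO)O)C(=C)CO[Si](C)(C)C(C)(C)C | intermediate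
12 | (2R)-5-(3-{[tert-butyl(dimethyl)silyl]oxy}prop-1-en-2-yl)-2-(2-hydroxyethyl)-2-methylfuran-3(2H)-one | C=C(CO[Si](C)(C)C(C)(C)C)C1=CC(=O)[C@@](C)(CCO)O1 | intermediate
13 | 2-[(2R)-5-(3-{[tert-butyl(dimethyl)silyl]oxy}prop-1-en-2-yl)-2-methyl-3-oxo-2,3-dihydrofuran-2-yl]acetaldehyde | C=C(CO[Si](C)(C)C(C)(C)C)C1=CC(=O)[C@@](C)(CC=O)O1 | intermediate
14 | acrolein | C=CC=O | starting material
15 | tert-butyldimethyl(prop-2-yn-1-yloxy)silane | C#CCO[Si](C)(C)C(C)(C)C | starting material
16 | methyl{3-{[tert-butyl(dimethyl)silyl]oxy}prop-1-yn-1-yl}zinc (not isolated) | C[Zn]C#CCO[Si](C)(C)C(C)(C)C | intermediate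
17 | (3R)-6-{[tert-butyl(dimethyl)silyl]oxy}hex-1-en-4-yn-3-ol | C=C[C@@H](O)C#CCO[Si](C)(C)C(C)(C)C | intermediate
18 | sodium (5R)-5-ethenyl-2,2-bis(2-methoxyethoxy)-3-({[tert-butyl(dimethyl)silyl]oxy}methyl)-2,5-dihydro-1,2-oxaaluminol-2-uide (not isolated) | [Na+].C=C[C@H]1O[Al-](OCCOC)(OCCOC)C(CO[Si](C)(C)C(C)(C)C)=C1 | intermediate
19 | (3R,4Z)-6-{[tert-butyl(dimethyl)silyl]oxy}-5-iodohexa-1,4-dien-3-ol | C=C[C@@H](O)/C=C(\I)CO[Si](C)(C)C(C)(C)C | intermediate
20 | (5R)-3-({[tert-butyl(dimethyl)silyl]oxy}methyl)-5-ethenylfuran-2(5H)-one | O=C1O[C@H](C=C)C=C1CO[Si](C)(C)C(C)(C)C | intermediate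
21 | (5R)-3-(bromomethyl)-5-ethenylfuran-2(5H)-one | O=C1O[C@H](C=C)C=C1CBr | intermediate
22 | {[(5R)-5-ethenyl-2-oxo-2,5-dihydrofuran-3-yl]methyl}zinc bromide (not isolated) | Br[Zn]CC1=C[C@@H](C=C)OC1=O | intermediate
23 | (2R)-5-(3-{[tert-butyl(dimethyl)silyl]oxy}prop-1-en-2-yl)-2-{(2S)-2-[(2R,3R)-2-ethenyl-4-methylidene-5-oxooxolan-3-yl]-2-hydroxyethyl}-2-methylfuran-3(2H)-one | C=C1C(=O)O[C@H](C=C)[C@H]1[C@@H](O)C[C@@]2(C)OC(=CC2=O)C(=C)CO[Si](C)(C)C(C)(C)C | intermediate
24 | tigloyl chloride, (2E)-2-methylbut-2-enoyl chloride | C/C=C(\C)C(=O)Cl | starting material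
25 | (1S)-2-[(2R)-5-(3-{[tert-butyl(dimethyl)silyl]oxy}prop-1-en-2-yl)-2-methyl-3-oxo-2,3-dihydrofuran-2-yl]-1-[(2R,3R)-2-ethenyl-4-methylidene-5-oxooxolan-3-yl]ethyl (2E)-2-methylbut-2-enoate | C=C1C(=O)O[C@H](C=C)[C@H]1[C@@H](OC(=O)/C(C)=C/C)C[C@@]2(C)OC(=CC2=O)C(=C)CO[Si](C)(C)C(C)(C)C | intermediate
26 | 15-O-(tert-butyldimethylsilyl)lychnophorolide B (4Z,6R,7R,8S,10R) | C=C1C(=O)O[C@@H]2/C=C(/CO[Si](C)(C)C(C)(C)C)C3=CC(=O)[C@@](C)(C[C@H](OC(=O)/C(C)=C/C)[C@@H]12)O3 | intermediate
27 | lychnophorolide B | C=C1C(=O)O[C@@H]2/C=C(/CO)C3=CC(=O)[C@@](C)(C[C@H](OC(=O)/C(C)=C/C)[C@@H]12)O3 | target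

Total step count: 15. Longest linear sequence: 9 steps (steps 1, 2, 5, 6, 7, 12, 13, 14, 15; the citramalate branch through steps 3 and 4 is equally long).

Steps most likely to fail:

Step 14. The C5 alkylidene may fail to engage the hindered, conjugated C4 olefin in the conformation imposed by the bulky C8 tiglate, so that dimerisation at C5, Ru–H olefin migration or capture of the carbene by the tiglate olefin takes over. The fallback closes the ring before the ester is installed. It sets out from 23, whose free C8 hydroxyl is smaller and can hydrogen-bond to the C1 ketone to turn the chain. Ring-closing metathesis under the step-14 conditions should give the ring-closed C8 alcohol F1. F1 is then acylated with 24 (pyridine, DMAP) and the route is rejoined at 26.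

Step 12. Open transition states in the aqueous medium may erode the C8 configuration, and β-elimination of the furanone oxygen from the aldehyde may compete with C–C bond formation. The fallback sets C8 by inversion instead of by the transition state. It sets out from 13 and 21: the C8 epimer F2 formed in the same coupling is separated and esterified with tiglic acid under Mitsunobu conditions (PPh3, DIAD, toluene, 0 °C → rt). Inversion at C8 gives the tiglate directly and the route is rejoined at 25.

Step 10. Pd(0) may ionise the allylic C6–O bond of the newly formed γ-vinyl butenolide (π-allyl formation and reclosure), or carbonate may deprotonate the γ-position; either erodes the C6 configuration. The fallback avoids palladium and base at the butenolide stage. It sets out from 19: t-BuLi (3 equiv, Et2O, −78 °C) should give the dilithio species F3 by deprotonation and iodine–lithium exchange with retention of olefin geometry. Carboxylation with CO2 and acidic work-up gives the hydroxy acid F4, which lactonises (cat. TsOH, CH2Cl2) and rejoins the route at 20.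

Further compounds
F1 | step 14 | 8-O-destigloyl-15-O-(tert-butyldimethylsilyl)lychnophorolide B (4Z,6R,7R,8S,10R) | C=C1C(=O)O[C@@H]2/C=C(/CO[Si](C)(C)C(C)(C)C)C3=CC(=O)[C@@](C)(C[C@H](O)[C@@H]12)O3
F2 | step 12 | (2R)-5-(3-{[tert-butyl(dimethyl)silyl]oxy}prop-1-en-2-yl)-2-{(2R)-2-[(2R,3R)-2-ethenyl-4-methylidene-5-oxooxolan-3-yl]-2-hydroxyethyl}-2-methylfuran-3(2H)-one (C8 epimer of 23) | C=C1C(=O)O[C@H](C=C)[C@H]1[C@H](O)C[C@@]2(C)OC(=CC2=O)C(=C)CO[Si](C)(C)C(C)(C)C
F3 | step 10 | lithium (3R,4E)-6-{[tert-butyl(dimethyl)silyl]oxy}-5-lithiohexa-1,4-dien-3-olate | C=C[C@@H](O[Li])/C=C(\[Li])CO[Si](C)(C)C(C)(C)C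
F4 | step 10 | (2Z,4R)-2-({[tert-butyl(dimethyl)silyl]oxy}methyl)-4-hydroxyhexa-2,5-dienoic acid | C=C[C@@H](O)/C=C(\C(=O)O)CO[Si](C)(C)C(C)(C)C
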